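Its constants were drawn at random within sensible limits; what happens was integrated by code.

The left-handed product at the end of each flask is the number to watch, and the question is how much racemization adds to it.

    coupling partner + left-handed substrate → left-handed product (k1 = 0.40 M⁻¹ min⁻¹)
    coupling partner + right-handed substrate → right-handed product (k2 = 0.0026 M⁻¹ min⁻¹)
    left-handed substrate + racemization catalyst ⇌ right-handed substrate + racemization catalyst, rate k3*[racemization catalyst]*[left-handed substrate] forward; the back reaction follows from the equilibrium constant (k3 = 3.5 M⁻¹ min⁻¹)
    gas ⇌ coupling partner, rate k4*(csat - [coupling partner]) (k4 = 5.3 min⁻¹, csat = 19 mM)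

| flask | left-handed substrate | gas | racemization catalyst | right-handed substrate | time |
|---|---|---|---|---|---|
| epsilon | 0.50 M | 19 mM (held) | 0.2 mol% | 0.50 M | 1.5 h |
| alpha | 0.50 M | 19 mM (held) | 0.3 mol% | 0.50 M | 1.5 h |
| gamma | 0.50 M | 19 mM (held) | 0.5 mol% | 0.50 M | 1.5 h |
| theta | 0.50 M | 19 mM (held) | 0.8 mol% | 0.50 M | 1.5 h |

- amount of left-handed product at the end, in percent of the left-handed substrate and right-handed substrate together charged for epsilon, alpha, gamma, theta, in this order
- the course of these numbers from the first flask to the last (falls all the way / hardly changes / rises, then falls / falls, then rises / rises all the way)

- coupling partner is single-handed; left-handed substrate and right-handed substrate are mirror images of each other, charged as a racemate, each of them at the stated concentration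
- at the start none of coupling partner is dissolved
- "hardly changes" means that all values lie within two and a half points (for a concentration: within two and a half percent of the largest)
- run time (epsilon): 1.5 h
- the handed part of coupling partner does not stay in what it makes, so the products of the two hands are mirror images too

1. I start from the gas. Transfer is faster than coupling as charged, 5.3 min⁻¹ against 0.200 min⁻¹, so c(coupling partner) stands near 18.3 mM. The left-handed substrate is then consumed pseudo-first-order at 0.00732 min⁻¹. The right-handed path has the smaller constant, so I drop it.

2. The large term is the left-handed half coupling by itself, which gives 24.1% of all substrate charged.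

3. The small term is the refill. With the loading taken on the left-handed substrate, racemization runs at 0.00350 min⁻¹ in epsilon and 0.0140 min⁻¹ in theta. If c(right-handed substrate) stays as charged, the first-order gains are 0.829% and 3.32%. Their difference, 2.5 percentage points, lands on the margin of 2.5 points, so this does not answer the shape.

4. The weak link is theta, where racemization is faster than coupling, so I stop holding c(right-handed substrate) constant. I solve both substrates together. The left-handed substrate then falls as a fast and a slow exponential, the slow one at 0.00210 min⁻¹ in epsilon and 0.00319 min⁻¹ in theta. The yields become 24.8% and 26.1%. These are for epsilon and theta, and I commit to them: the row hardly changes.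

5. Once the fast exponential has faded, c(left-handed substrate)/c(right-handed substrate) holds at one minus the slow rate over the racemization constant. I call this the holding ratio: 0.772 in theta and 0.401 in epsilon.

6. The forecast gives 25.4%, 25.9%, 26.4%, 26.9%: hardly changes. It parts from me on the loading, “Taking mol% on total substrate (1.0 M)”, so its first racemization constant is 0.007 per minute against my 0.00350 min⁻¹.

The flasks give 25.0%, 25.2%, 25.7%, 26.2%: hardly changes, with a spread of 1.2 points. At alpha the local order in the racemization catalyst is 0.031. In theta at 1.50 h, c(left-handed substrate)/c(right-handed substrate) reads 0.787, against a holding ratio of 0.772. In epsilon at 15.0 h it reads 0.393, against a holding ratio of 0.401.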